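**Remarks on the chemistry (assumptions)**

- Amine of the key step: diarylprolinol silyl ethers direct reagents to the face away from the diphenyl(silyloxy)methyl group, on the E,s-trans iminium ion and on the E-enamine alike. On that model the (R)-amine should give 4S in the iminium stage and 3R in the enamine stage, which is the 3,4-cis pair the target needs; the (S)-amine would give 3S,4R. The route therefore uses the (R)-amine for both stages.
- O7 of the phenol partner is carried as an allyl ether, not a benzyl ether, so that this one phenol can be set free before the last C–C bond is made.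
- 3-(Allyloxy)phenol is taken as a catalogue compound (otherwise one monoallylation of resorcinol supplies it).
- Ep = 6-bromo-3,5,7,3',4'-penta-O-benzyl-(2R,3R)-epicatechin-8-yl.

## Structural features

The target is a linear trimer of three flavan-3-ol units, each a benzopyran (rings A and C) with a pendant aryl ring B. The top and middle units are 5-deoxy (7-hydroxy) flavans with pyrogallol B rings; the bottom unit is (−)-epicatechin. C4 of the top unit is bonded to C8 of the middle unit and C4 of the middle unit to C8 of the bottom unit, so both linking carbons are doubly benzylic methines. There are eight stereocentres: every unit is 2R,3R (2,3-cis); C4 of the top unit (R) is trans to its C3 hydroxyl, whereas C4 of the middle unit (S) is cis to its C3 hydroxyl, so C2, C3 and C4 of the middle ring C are contiguous and all-cis. Fragile features are the thirteen free phenols (the pyrogallol rings oxidise easily, above all in base), the benzylic C2–O1 ethers, C2 (epimerisable through ring opening in base) and the electron-rich rings and interflavan bonds towards acid and electrophiles. The difficulty is twofold: the all-cis middle ring C cannot come from the usual C4-cation coupling, which gives 3,4-trans, and the top unit must be joined at C8 of a 5-deoxy ring A that by itself reacts at C6. The key step exploits that C2, C3 and C4 of the middle unit are a three-carbon chain at the aldehyde oxidation level on C8 of the epicatechin unit, flanked by O1 and C4a of a resorcinol-type ring A: C4 and C3 are the β- and α-carbons of an enal and C2 is its carbonyl carbon.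

## Logic of the disconnections

34 to 33: thirteen O–benzyl bonds and three aryl C–Br bonds are cut. All phenols are masked alike and the bromines serve as blocking groups, so one hydrogenolysis finishes the synthesis. The forward step must spare the benzylic C2–O1 ethers and the C4 methines and must buffer the HBr that is set free.

33 to 25 and 32: the bond C4 (top)–C8 (middle) is cut. This is the classical benzylic-cation bond of this compound class and it separates a chiral-pool monomer from the dimer. The forward step demands attack only at C8 of 25 (both C6 positions are brominated and the 7-hydroxyl is free to activate its ortho carbon), on the face trans to the C3 hydroxyl of 32, and no self-alkylation of 32 (its own C6 is brominated).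

25 to 24, 23, then 19 and 22 (from 21): the O–allyl bond, the C2–H bond and the C2–aryl (ring B) bond of the middle unit are cut in turn. Ring B enters as an aryllithium on a lactone carbonyl and C2 is then set by hydride delivery. This reduces the all-cis triad to a lactone with only C3 and C4. The forward steps demand a single addition to the lactone and hydride attack on the face opposite the cis substituents at C3 and C4.

19 to 14 (through 18, 17, 16, 15): no skeletal bond is cut; C2 changes oxidation level and the O3 benzoate is exchanged for benzyl, because a benzoate cannot survive an aryllithium. The demand is that C3, α to a masked aldehyde, is never exposed as a free α-hydroxy aldehyde in base, hence the acetal.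

14 to 9, 11 and 12: C4–C4a, C3–O and O1–C2 are cut. This removes ring C of the middle unit with two stereocentres in one operation and leads to an enal, a phenol and a peroxide. The demand is catalyst control of both new centres and ortho C-alkylation of 11 at the carbon para to its ether.

9 to 7, 6, 4, 3, 2 and 1: the Cα=Cβ bond of the enal (Wittig), the C6–Br bond, the C8–CHO bond (through the 8-bromide) and the benzyl ethers are cut back to the chiral-pool flavan. Each forward step relies on the graded reactivity of the phloroglucinol ring A: C8 first, then C6.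

11 to 10: the C–Br bond is cut; bromination must go para to the free hydroxyl.

32 to 31, 30, 29, 27 and 26: the C6–Br bond is cut, C3 is inverted through its ketone, the C4 methoxy group is traced to the C4 carbonyl, and the benzyl ethers are removed. The chiral pool supplies C2; the forward sequence must turn 2,3-trans into 2,3-cis and keep a leaving group at C4.

21 to 20: three O–benzyl bonds are cut.

## Other disconnections considered

Alternative 1: The cut runs through ring A of the middle unit (C8–C8a, C6–C7, C4a–C8a). The ring would be assembled from siloxyalkyne A2, already attached to C4 of the finished top flavan, and diazoketone A3. Forward, photochemical Wolff rearrangement of A3 would give a vinylketene that adds [2+2] to A2; four-electron opening of the cyclobutenone and six-electron closure would give phenol A1 (free C8a hydroxyl, C7 silyl ether, acetal carbon on C4a).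
- In its favour: the C4 (top)–C8 (middle) bond is never made by Friedel–Crafts attack at a reluctant position; the substitution pattern of ring A follows from the regiochemistry of the cycloaddition; the two ring A oxygens come out differentiated.
- Against it here: in A1 the whole middle ring C, with its three all-cis centres and the bond to the epicatechin unit, is still missing and would have to be grown from the acetal carbon under the influence of a remote top unit. The benzylated flavan must survive irradiation and heating, and A2 and A3 are multi-step reagents.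
- Comparison: on the regiochemistry of the top–middle bond alternative 1 is the better plan (no bromine, no late coupling). As a reaction type it is better precedented than the chosen key step. On step economy and on the central stereochemical problem it is weaker, because the key step is spent on an aromatic ring and the all-cis ring C is left to a long linear sequence, while the chosen plan sets C3 and C4 and closes ring C at once.

Alternative 2: The cut is O1–C2 and C3–O of the middle unit, back to Z-alkene A5, a 1,3-diarylpropene whose C4 already carries ring A as a free phenol and the epicatechin unit. Forward, a peracid held by the phenol would epoxidise the alkene on the ring A face, and the phenol would open the epoxide at the benzylic carbon with inversion (6-endo) to give A4.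
- In its favour: Z geometry translates into 2,3-cis; allylic 1,3-strain of a Z-alkene holds C4–H in the alkene plane, so the two aryl groups on C4 differentiate the faces; C2 is set without an organometallic addition or an oxocarbenium reduction; no protecting-group exchange is needed.
- Against it here: A5 needs its C4 centre from a separate asymmetric step and a Z-selective alkene synthesis. Direction of a peracid by a phenol is far less established than by an allylic alcohol, and peracids attack electron-rich phenols. The trialkoxyphenyl group favours ionisation at C2, which erodes inversion towards the 2,3-trans isomer, and 5-exo opening to a dihydrobenzofuran competes.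
- Comparison: after its key step alternative 2 is clearly shorter (A4 corresponds to 24 without the lactol and lactone steps), and here it is the better plan. In securing C4 the two plans are equal in that both need an asymmetric conjugate addition, but the chosen plan gains C3 in the same operation. For C2, hydride delivery anti to two cis substituents is judged more reliable than inversion at an electron-rich benzylic epoxide.

Alternative 3: The cut is C4–C4a of the top unit, back to carbinol A7, an acyclic 3-benzyloxyphenyl ether whose future C4 already carries the 2,6-dioxygenated bromoarene that becomes ring A of the middle unit. Forward, acid would ionise the carbinol and the ether ring would attack para to its benzyloxy group to give A6.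
- In its favour: the crowded C4–C8 bond is made early as an aryl-metal addition to an aldehyde; the closure is intramolecular and uses the best position of the nucleophile; the di-ortho-substituted aryl group on the cation lies perpendicular, so allylic strain lets the C3 substituent send the ring to the trans face; A6 carries a bromine at the future C4a and an allyl ether at the future O1 as handles.
- Against it here: C2 and C3 of the top unit must be made by asymmetric synthesis, so the chiral-pool flavanonol is given up; attack between the two oxygens of the ether must be excluded; the whole middle ring C and the epicatechin unit remain to be built on a large acid-sensitive intermediate.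
- Comparison: for the top–middle bond alternative 3 is better than the chosen plan, whose weakest step outside the key step is exactly this bond. In stereocontrol at C4 of the top unit the two are equal (both rely on the C3 substituent). In convergence and step count the chosen plan is ahead, since it joins three fragments of similar size and builds the all-cis ring first.

Key step: step 8

## Route

Step 1
Reactants: 1 (−)-epicatechin
Product: 2 5,7,3',4'-tetra-O-benzyl-(−)-epicatechin
Conditions: BnBr, K2CO3, DMF, 0 °C → rt, N2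
Reagents that add atoms: benzyl bromide BrCc1ccccc1
Why: Williamson ether synthesis; carbonate alkylates the four phenols and leaves the aliphatic 3-OH; room temperature avoids C2 epimerisation.

Step 2
Reactants: 2 5,7,3',4'-tetra-O-benzyl-(−)-epicatechin
Product: 3 3,5,7,3',4'-penta-O-benzyl-(−)-epicatechin
Conditions: NaH, BnBr, n-Bu4NI (cat.), DMF, 0 °C → rt
Reagents that add atoms: benzyl bromide BrCc1ccccc1
Why: Williamson etherification of the secondary alkoxide, so that the organolithium and strong-base steps meet no free hydroxyl.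

Step 3
Reactants: 3 3,5,7,3',4'-penta-O-benzyl-(−)-epicatechin
Product: 4 8-bromo-3,5,7,3',4'-penta-O-benzyl-(−)-epicatechin
Conditions: NBS (1.0 equiv), CH2Cl2, −78 → −20 °C
Reagents that add atoms: N-bromosuccinimide O=C1CCC(=O)N1Br
Why: Electrophilic aromatic bromination; C8 is the preferred site of the benzylated phloroglucinol ring, and one equivalent at low temperature leaves C6 and ring B alone.

Step 4
Reactants: 4 8-bromo-3,5,7,3',4'-penta-O-benzyl-(−)-epicatechin
Product: 6 8-formyl-3,5,7,3',4'-penta-O-benzyl-(−)-epicatechin, via 8-lithio arene 5 (not isolated)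
Conditions: n-BuLi, THF, −78 °C; then DMF; aq. NH4Cl
Reagents that add atoms: N,N-dimethylformamide CN(C)C=O
Why: Bromine–lithium exchange, then formylation of the aryllithium with DMF; at −78 °C exchange is faster than attack on the benzyl ethers.

Step 5
Reactants: 6 8-formyl-3,5,7,3',4'-penta-O-benzyl-(−)-epicatechin
Product: 7 6-bromo-8-formyl-3,5,7,3',4'-penta-O-benzyl-(−)-epicatechin
Conditions: NBS (1.05 equiv), CH2Cl2, 0 °C → rt
Reagents that add atoms: N-bromosuccinimide O=C1CCC(=O)N1Br
Why: Electrophilic aromatic bromination at C6, the only free position of ring A; it is flanked by two benzyloxy groups and only meta to the formyl group, so ring A should still react ahead of ring B.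

Step 6
Reactants: 7 6-bromo-8-formyl-3,5,7,3',4'-penta-O-benzyl-(−)-epicatechin
Product: 9 (E)-3-(6-bromo-3,5,7,3',4'-penta-O-benzylepicatechin-8-yl)acrolein, via vinyl dioxolane 8 (not isolated)
Conditions: [(1,3-dioxolan-2-yl)methyl]PPh3Br, t-BuOK, THF, 0 °C → rt; then 1 M HCl, THF, rt
Reagents that add atoms: (1,3-dioxolan-2-ylmethyl)triphenylphosphonium bromide [Br-].C1COC(O1)C[P+](c1ccccc1)(c1ccccc1)c1ccccc1; water O
Why: Wittig reaction with a two-carbon acetal ylide, then acid hydrolysis, which unmasks the aldehyde and equilibrates the alkene to E; this avoids the double homologation risked with a formyl ylide on an unreactive, hindered aldehyde.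

Step 7
Reactants: 10 3-(allyloxy)phenol
Product: 11 4-bromo-3-(allyloxy)phenol
Conditions: NBS (1.0 equiv), CH2Cl2, −78 → −30 °C
Reagents that add atoms: N-bromosuccinimide O=C1CCC(=O)N1Br
Why: Electrophilic bromination para to the free hydroxyl, the stronger director; the isomer brominated para to the ether is the expected minor product and is removed by chromatography.

Step 8
Reactants: 9 (E)-3-(6-bromo-3,5,7,3',4'-penta-O-benzylepicatechin-8-yl)acrolein; 11 4-bromo-3-(allyloxy)phenol; 12 dibenzoyl peroxide
Product: 14 (3R,4S)-7-(allyloxy)-6-bromo-2-hydroxy-4-Ep-chroman-3-yl benzoate (3,4-cis; lactol anomers), via Friedel–Crafts lactol 13 (not isolated)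
Conditions: (R)-α,α-diphenylprolinol trimethylsilyl ether (20 mol%), PhCO2H (20 mol%), toluene, rt; then 12, hydroquinone (10 mol%), THF, 0 °C
Reagents that add atoms: none
Why: Proposed new method: the (R)-amine and 9 form the E-iminium ion, and 11 adds through its ortho carbon (C4–C4a) on the face left open by the diphenyl(silyloxy)methyl group. Hydrolysis gives lactol 13, whose open hydroxy aldehyde is converted by the same amine into the E-enamine; this attacks the O–O bond of 12 (C3–O), and the phenol then recloses onto the aldehyde (O1–C2) by 6-exo-trig hemiacetalisation, the only ring closed. The closest known reaction types are the iminium-catalysed Friedel–Crafts/hemiacetalisation of electron-rich phenols with enals to 4-aryl-chroman-2-ols and the enamine α-benzoyloxylation of aldehydes with dibenzoyl peroxide under diarylprolinol silyl ether catalysis; new are their union in one flask and the β-(2,6-dialkoxyaryl) enal. C4 is controlled by the shielding group of the amine in the iminium stage (expected S) and C3 by the same group in the enamine stage (expected R); both reagents enter on the same face of the extended chain, which corresponds to 3,4-cis in the ring, so one enantiomer of the amine serves both stages. The anomeric carbon is left uncontrolled and is removed later. The step needs ortho C-alkylation para to the allyloxy group: bromine closes the position para to the hydroxyl, the carbon between the two oxygens is crowded, and O-addition is reversible. 12 is added only after 9 is consumed, because it would otherwise oxidise the amine and the phenol during the slow first stage. Closure to the lactol takes the α-acyloxy aldehyde out of the enamine equilibrium and so protects C3 from epimerisation.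

Step 9
Reactants: 14 (3R,4S)-7-(allyloxy)-6-bromo-2-hydroxy-4-Ep-chroman-3-yl benzoate
Product: 15 (3R,4S)-7-(allyloxy)-6-bromo-2-methoxy-4-Ep-chroman-3-yl benzoate (acetal anomers)
Conditions: MeOH, CSA (cat.), CH2Cl2, rt
Reagents that add atoms: methanol CO
Why: Fischer-type acetalisation of the lactol; it blocks the anomeric position so that the benzoate can be exchanged without opening to an α-hydroxy aldehyde that could epimerise at C3.

Step 10
Reactants: 15 (3R,4S)-7-(allyloxy)-6-bromo-2-methoxy-4-Ep-chroman-3-yl benzoate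
Product: 16 (3R,4S)-7-(allyloxy)-6-bromo-2-methoxy-4-Ep-chroman-3-ol
Conditions: K2CO3 (cat.), MeOH/THF, rt
Reagents that add atoms: none
Why: Base-catalysed transesterification of the secondary benzoate; the acetal, the aryl bromides and the allyl ether are inert.

Step 11
Reactants: 16 (3R,4S)-7-(allyloxy)-6-bromo-2-methoxy-4-Ep-chroman-3-ol
Product: 17 (3R,4S)-7-(allyloxy)-3-(benzyloxy)-6-bromo-2-methoxy-4-Ep-chroman
Conditions: NaH, BnBr, n-Bu4NI (cat.), DMF, 0 °C → rt
Reagents that add atoms: benzyl bromide BrCc1ccccc1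
Why: Williamson etherification; benzyl at O3 survives the aryllithium and Lewis acid steps and leaves with the other benzyl groups at the end.

Step 12
Reactants: 17 (3R,4S)-7-(allyloxy)-3-(benzyloxy)-6-bromo-2-methoxy-4-Ep-chroman
Product: 18 (3R,4S)-7-(allyloxy)-3-(benzyloxy)-6-bromo-4-Ep-chroman-2-ol (lactol anomers)
Conditions: 1 M HCl, THF, 50 °C
Reagents that add atoms: water O
Why: Acid hydrolysis of the mixed aryl alkyl acetal; the brominated 5-deoxy ring A makes the C4–aryl bond resistant to acid.

Step 13
Reactants: 18 (3R,4S)-7-(allyloxy)-3-(benzyloxy)-6-bromo-4-Ep-chroman-2-ol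
Product: 19 (3R,4S)-7-(allyloxy)-3-(benzyloxy)-6-bromo-4-Ep-chroman-2-one (cis lactone)
Conditions: TEMPO (10 mol%), PhI(OAc)2, CH2Cl2, rt
Reagents that add atoms: none
Why: Oxoammonium (TEMPO) oxidation of a lactol to the lactone; neutral conditions preserve C3, now α to a carbonyl.

Step 14
Reactants: 20 5-bromopyrogallol
Product: 21 5-bromo-1,2,3-tris(benzyloxy)benzene
Conditions: BnBr, K2CO3, DMF, rt → 50 °C, N2
Reagents that add atoms: benzyl bromide BrCc1ccccc1
Why: Williamson ether synthesis on the three phenols under exclusion of air.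

Step 15
Reactants: 19 (3R,4S)-7-(allyloxy)-3-(benzyloxy)-6-bromo-4-Ep-chroman-2-one; 21 5-bromo-1,2,3-tris(benzyloxy)benzene
Product: 23 (3R,4S)-7-(allyloxy)-3-(benzyloxy)-6-bromo-2-[3,4,5-tris(benzyloxy)phenyl]-4-Ep-chroman-2-ol (hemiketal in equilibrium with its open hydroxy ketone), via aryllithium 22 (not isolated)
Conditions: 21, n-BuLi, THF, −78 °C; then 19, THF, −78 °C; aq. NH4Cl
Reagents that add atoms: none
Why: Bromine–lithium exchange on 21, then addition of the aryllithium to the aryl lactone; at −78 °C carbonyl addition should outrun exchange with the aryl bromides of 19 and enolisation, and the hindered, electron-rich keto-phenoxide resists a second addition.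

Step 16
Reactants: 23 (3R,4S)-7-(allyloxy)-3-(benzyloxy)-6-bromo-2-[3,4,5-tris(benzyloxy)phenyl]-4-Ep-chroman-2-ol
Product: 24 (2R,3R,4S)-7-(allyloxy)-3-(benzyloxy)-6-bromo-2-[3,4,5-tris(benzyloxy)phenyl]-4-Ep-chroman (all-cis)
Conditions: Et3SiH, BF3·OEt2, CH2Cl2/MeCN, −40 → −20 °C
Reagents that add atoms: none
Why: Ionic hydrogenation of a hemiketal, as in C-aryl glycoside synthesis; BF3 gives the 2-aryl oxocarbenium ion and the silane delivers hydride to the face opposite the cis C3 benzyloxy and C4 aryl groups, so the aryl group at the new C2 centre (R) ends cis to both.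

Step 17
Reactants: 24 (2R,3R,4S)-7-(allyloxy)-3-(benzyloxy)-6-bromo-2-[3,4,5-tris(benzyloxy)phenyl]-4-Ep-chroman
Product: 25 (2R,3R,4S)-3-(benzyloxy)-6-bromo-2-[3,4,5-tris(benzyloxy)phenyl]-4-Ep-chroman-7-ol
Conditions: Pd(PPh3)4 (5 mol%), morpholine, THF, rt
Reagents that add atoms: none
Why: Tsuji–Trost deallylation through a π-allyl complex of zerovalent palladium trapped by morpholine; at room temperature oxidative addition into the electron-rich, hindered aryl bromides should not compete.

Step 18
Reactants: 26 (+)-dihydrorobinetin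
Product: 27 (2R,3R)-7-(benzyloxy)-3-hydroxy-2-[3,4,5-tris(benzyloxy)phenyl]chroman-4-one
Conditions: BnBr, K2CO3, DMF, rt, N2
Reagents that add atoms: benzyl bromide BrCc1ccccc1
Why: Williamson ether synthesis; the four phenols react and the α-hydroxy ketone hydroxyl does not; exclusion of air limits oxidation to the flavonol.

Step 19
Reactants: 27 (2R,3R)-7-(benzyloxy)-3-hydroxy-2-[3,4,5-tris(benzyloxy)phenyl]chroman-4-one
Product: 29 (2R,3S,4R)-7-(benzyloxy)-4-methoxy-2-[3,4,5-tris(benzyloxy)phenyl]chroman-3-ol, via flavan-3,4-diol 28 (not isolated)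
Conditions: NaBH4, THF/MeOH, 0 °C; then HCl/MeOH (pH 1), rt
Reagents that add atoms: methanol CO
Why: Hydride reduction of the aryl ketone gives the 3,4-trans diol; only its benzylic hydroxyl is then exchanged for methoxy by SN1 solvolysis, mainly trans to O3. A minor C4 epimer does not matter because C4 is ionised in step 23.

Step 20
Reactants: 29 (2R,3S,4R)-7-(benzyloxy)-4-methoxy-2-[3,4,5-tris(benzyloxy)phenyl]chroman-3-ol
Product: 30 (2R,4R)-7-(benzyloxy)-4-methoxy-2-[3,4,5-tris(benzyloxy)phenyl]chroman-3-one
Conditions: Dess–Martin periodinane, NaHCO3, CH2Cl2, 0 °C → rt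
Reagents that add atoms: none
Why: Dess–Martin oxidation of the secondary alcohol; buffered, non-basic conditions avoid enolisation towards C2.

Step 21
Reactants: 30 (2R,4R)-7-(benzyloxy)-4-methoxy-2-[3,4,5-tris(benzyloxy)phenyl]chroman-3-one
Product: 31 (2R,3R,4R)-7-(benzyloxy)-4-methoxy-2-[3,4,5-tris(benzyloxy)phenyl]chroman-3-ol (2,3-cis)
Conditions: LiBH(s-Bu)3, THF, −78 °C; aq. NH4Cl
Reagents that add atoms: none
Why: The bulky hydride attacks the flavan-3-one on the face opposite the equatorial C2 aryl and C4 methoxy groups and gives the axial 3-hydroxyl cis to the aryl group, as in the known oxidation–reduction inversion of catechin to epicatechin ethers.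

Step 22
Reactants: 31 (2R,3R,4R)-7-(benzyloxy)-4-methoxy-2-[3,4,5-tris(benzyloxy)phenyl]chroman-3-ol
Product: 32 (2R,3R,4R)-7-(benzyloxy)-6-bromo-4-methoxy-2-[3,4,5-tris(benzyloxy)phenyl]chroman-3-ol
Conditions: NBS (1.0 equiv), CH2Cl2, −78 → −30 °C
Reagents that add atoms: N-bromosuccinimide O=C1CCC(=O)N1Br
Why: Electrophilic aromatic bromination; C6 of ring A (para to O1, ortho to the benzyloxy group, open on one side) should react before the doubly flanked positions of ring B. The bromine keeps this unit from alkylating itself in step 23.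

Step 23
Reactants: 25 (2R,3R,4S)-3-(benzyloxy)-6-bromo-2-[3,4,5-tris(benzyloxy)phenyl]-4-Ep-chroman-7-ol; 32 (2R,3R,4R)-7-(benzyloxy)-6-bromo-4-methoxy-2-[3,4,5-tris(benzyloxy)phenyl]chroman-3-ol
Product: 33 protected trimer: 25 bearing at C8 the (2R,3R,4R)-7-(benzyloxy)-6-bromo-3-hydroxy-2-[3,4,5-tris(benzyloxy)phenyl]chroman-4-yl group
Conditions: BF3·OEt2, CH2Cl2, −30 → 0 °C, slow addition of 32
Reagents that add atoms: none
Why: Friedel–Crafts interflavan coupling: BF3 ionises the benzylic methyl ether and the cation is attacked by C8 of 25, the only free activated carbon (ortho to the free 7-hydroxyl; C6 of both lower units is brominated). Attack comes trans to the axial 3-hydroxyl of the 2,3-cis unit, giving the 3,4-trans bond (C4 R); slow addition keeps the concentration of 32 low.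

Step 24
Reactants: 33 protected trimer
Product: 34 target trimer
Conditions: H2 (1 atm), Pd(OH)2/C, Et3N, THF/MeOH/H2O, rt
Reagents that add atoms: none
Why: Hydrogenolysis cleaves the thirteen benzyl ethers and the three aryl C–Br bonds in one operation; Et3N takes up HBr so the interflavan bonds are not exposed to acid; degassed solvents and slight acidification before filtration protect the pyrogallol rings.

## Compound list

(Ep = 6-bromo-3,5,7,3',4'-penta-O-benzyl-(2R,3R)-epicatechin-8-yl)

1 | (−)-epicatechin, (2R,3R) | Oc1cc(O)c2c(c1)O[C@H](c1ccc(O)c(O)c1)[C@H](O)C2 | starting material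
2 | 5,7,3',4'-tetra-O-benzyl-(−)-epicatechin | c9ccccc9COc1cc(OCc9ccccc9)c2c(c1)O[C@H](c1ccc(OCc9ccccc9)c(OCc9ccccc9)c1)[C@H](O)C2 | intermediate
3 | 3,5,7,3',4'-penta-O-benzyl-(−)-epicatechin | c9ccccc9COc1cc(OCc9ccccc9)c2c(c1)O[C@H](c1ccc(OCc9ccccc9)c(OCc9ccccc9)c1)[C@H](OCc9ccccc9)C2 | intermediate
4 | 8-bromo-3,5,7,3',4'-penta-O-benzyl-(−)-epicatechin | Brc1c(OCc9ccccc9)cc(OCc9ccccc9)c2c1O[C@H](c1ccc(OCc9ccccc9)c(OCc9ccccc9)c1)[C@H](OCc9ccccc9)C2 | intermediate
5 | 8-lithio-3,5,7,3',4'-penta-O-benzyl-(−)-epicatechin | [Li]c1c(OCc9ccccc9)cc(OCc9ccccc9)c2c1O[C@H](c1ccc(OCc9ccccc9)c(OCc9ccccc9)c1)[C@H](OCc9ccccc9)C2 | intermediate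
6 | 8-formyl-3,5,7,3',4'-penta-O-benzyl-(−)-epicatechin | O=Cc1c(OCc9ccccc9)cc(OCc9ccccc9)c2c1O[C@H](c1ccc(OCc9ccccc9)c(OCc9ccccc9)c1)[C@H](OCc9ccccc9)C2 | intermediate
7 | 6-bromo-8-formyl-3,5,7,3',4'-penta-O-benzyl-(−)-epicatechin | O=Cc1c(OCc9ccccc9)c(Br)c(OCc9ccccc9)c2c1O[C@H](c1ccc(OCc9ccccc9)c(OCc9ccccc9)c1)[C@H](OCc9ccccc9)C2 | intermediate
8 | 6-bromo-8-[2-(1,3-dioxolan-2-yl)vinyl]-3,5,7,3',4'-penta-O-benzyl-(−)-epicatechin (E/Z mixture) | C1COC(O1)C=Cc1c(OCc9ccccc9)c(Br)c(OCc9ccccc9)c2c1O[C@H](c1ccc(OCc9ccccc9)c(OCc9ccccc9)c1)[C@H](OCc9ccccc9)C2 | intermediate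
9 | (E)-3-(6-bromo-3,5,7,3',4'-penta-O-benzylepicatechin-8-yl)acrolein | O=C/C=C/c1c(OCc9ccccc9)c(Br)c(OCc9ccccc9)c2c1O[C@H](c1ccc(OCc9ccccc9)c(OCc9ccccc9)c1)[C@H](OCc9ccccc9)C2 | intermediate
10 | 3-(allyloxy)phenol | Oc1cccc(OCC=C)c1 | starting material
11 | 4-bromo-3-(allyloxy)phenol | Oc1ccc(Br)c(OCC=C)c1 | intermediate
12 | dibenzoyl peroxide | O=C(OOC(=O)c1ccccc1)c1ccccc1 | starting material
13 | (4S)-7-(allyloxy)-6-bromo-4-Ep-chroman-2-ol (lactol anomers) | c1c(OCC=C)c(Br)cc2c1OC(O)C[C@@H]2c1c(OCc9ccccc9)c(Br)c(OCc9ccccc9)c2c1O[C@H](c1ccc(OCc9ccccc9)c(OCc9ccccc9)c1)[C@H](OCc9ccccc9)C2 | intermediate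
14 | (3R,4S)-7-(allyloxy)-6-bromo-2-hydroxy-4-Ep-chroman-3-yl benzoate (3,4-cis; lactol anomers) | c1c(OCC=C)c(Br)cc2c1OC(O)[C@H](OC(=O)c1ccccc1)[C@@H]2c1c(OCc9ccccc9)c(Br)c(OCc9ccccc9)c2c1O[C@H](c1ccc(OCc9ccccc9)c(OCc9ccccc9)c1)[C@H](OCc9ccccc9)C2 | intermediate
15 | (3R,4S)-7-(allyloxy)-6-bromo-2-methoxy-4-Ep-chroman-3-yl benzoate (acetal anomers) | c1c(OCC=C)c(Br)cc2c1OC(OC)[C@H](OC(=O)c1ccccc1)[C@@H]2c1c(OCc9ccccc9)c(Br)c(OCc9ccccc9)c2c1O[C@H](c1ccc(OCc9ccccc9)c(OCc9ccccc9)c1)[C@H](OCc9ccccc9)C2 | intermediate
16 | (3R,4S)-7-(allyloxy)-6-bromo-2-methoxy-4-Ep-chroman-3-ol | c1c(OCC=C)c(Br)cc2c1OC(OC)[C@H](O)[C@@H]2c1c(OCc9ccccc9)c(Br)c(OCc9ccccc9)c2c1O[C@H](c1ccc(OCc9ccccc9)c(OCc9ccccc9)c1)[C@H](OCc9ccccc9)C2 | intermediate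
17 | (3R,4S)-7-(allyloxy)-3-(benzyloxy)-6-bromo-2-methoxy-4-Ep-chroman | c1c(OCC=C)c(Br)cc2c1OC(OC)[C@H](OCc9ccccc9)[C@@H]2c1c(OCc9ccccc9)c(Br)c(OCc9ccccc9)c2c1O[C@H](c1ccc(OCc9ccccc9)c(OCc9ccccc9)c1)[C@H](OCc9ccccc9)C2 | intermediate
18 | (3R,4S)-7-(allyloxy)-3-(benzyloxy)-6-bromo-4-Ep-chroman-2-ol (lactol anomers) | c1c(OCC=C)c(Br)cc2c1OC(O)[C@H](OCc9ccccc9)[C@@H]2c1c(OCc9ccccc9)c(Br)c(OCc9ccccc9)c2c1O[C@H](c1ccc(OCc9ccccc9)c(OCc9ccccc9)c1)[C@H](OCc9ccccc9)C2 | intermediate
19 | (3R,4S)-7-(allyloxy)-3-(benzyloxy)-6-bromo-4-Ep-chroman-2-one (cis lactone) | c1c(OCC=C)c(Br)cc2c1OC(=O)[C@H](OCc9ccccc9)[C@@H]2c1c(OCc9ccccc9)c(Br)c(OCc9ccccc9)c2c1O[C@H](c1ccc(OCc9ccccc9)c(OCc9ccccc9)c1)[C@H](OCc9ccccc9)C2 | intermediate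
20 | 5-bromopyrogallol | Oc1cc(Br)cc(O)c1O | starting material
21 | 5-bromo-1,2,3-tris(benzyloxy)benzene | c9ccccc9COc1cc(Br)cc(OCc9ccccc9)c1OCc9ccccc9 | intermediate
22 | 3,4,5-tris(benzyloxy)phenyllithium | [Li]c1cc(OCc9ccccc9)c(OCc9ccccc9)c(OCc9ccccc9)c1 | intermediate
23 | (3R,4S)-7-(allyloxy)-3-(benzyloxy)-6-bromo-2-[3,4,5-tris(benzyloxy)phenyl]-4-Ep-chroman-2-ol (hemiketal; C2 not defined) | c1c(OCC=C)c(Br)cc2c1OC(O)(c1cc(OCc9ccccc9)c(OCc9ccccc9)c(OCc9ccccc9)c1)[C@H](OCc9ccccc9)[C@@H]2c1c(OCc9ccccc9)c(Br)c(OCc9ccccc9)c2c1O[C@H](c1ccc(OCc9ccccc9)c(OCc9ccccc9)c1)[C@H](OCc9ccccc9)C2 | intermediate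
24 | (2R,3R,4S)-7-(allyloxy)-3-(benzyloxy)-6-bromo-2-[3,4,5-tris(benzyloxy)phenyl]-4-Ep-chroman (all-cis) | c1c(OCC=C)c(Br)cc2c1O[C@H](c1cc(OCc9ccccc9)c(OCc9ccccc9)c(OCc9ccccc9)c1)[C@H](OCc9ccccc9)[C@@H]2c1c(OCc9ccccc9)c(Br)c(OCc9ccccc9)c2c1O[C@H](c1ccc(OCc9ccccc9)c(OCc9ccccc9)c1)[C@H](OCc9ccccc9)C2 | intermediate
25 | (2R,3R,4S)-3-(benzyloxy)-6-bromo-2-[3,4,5-tris(benzyloxy)phenyl]-4-Ep-chroman-7-ol | c1c(O)c(Br)cc2c1O[C@H](c1cc(OCc9ccccc9)c(OCc9ccccc9)c(OCc9ccccc9)c1)[C@H](OCc9ccccc9)[C@@H]2c1c(OCc9ccccc9)c(Br)c(OCc9ccccc9)c2c1O[C@H](c1ccc(OCc9ccccc9)c(OCc9ccccc9)c1)[C@H](OCc9ccccc9)C2 | intermediate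
26 | (+)-dihydrorobinetin, (2R,3R), 2,3-trans | Oc1ccc2c(c1)O[C@H](c1cc(O)c(O)c(O)c1)[C@@H](O)C2=O | starting material
27 | (2R,3R)-7-(benzyloxy)-3-hydroxy-2-[3,4,5-tris(benzyloxy)phenyl]chroman-4-one | c9ccccc9COc1ccc2c(c1)O[C@H](c1cc(OCc9ccccc9)c(OCc9ccccc9)c(OCc9ccccc9)c1)[C@@H](O)C2=O | intermediate
28 | (2R,3S,4R)-7-(benzyloxy)-2-[3,4,5-tris(benzyloxy)phenyl]chroman-3,4-diol (2,3-trans-3,4-trans) | c9ccccc9COc1ccc2c(c1)O[C@H](c1cc(OCc9ccccc9)c(OCc9ccccc9)c(OCc9ccccc9)c1)[C@@H](O)[C@@H]2O | intermediate
29 | (2R,3S,4R)-7-(benzyloxy)-4-methoxy-2-[3,4,5-tris(benzyloxy)phenyl]chroman-3-ol | c9ccccc9COc1ccc2c(c1)O[C@H](c1cc(OCc9ccccc9)c(OCc9ccccc9)c(OCc9ccccc9)c1)[C@@H](O)[C@@H]2OC | intermediate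
30 | (2R,4R)-7-(benzyloxy)-4-methoxy-2-[3,4,5-tris(benzyloxy)phenyl]chroman-3-one | c9ccccc9COc1ccc2c(c1)O[C@H](c1cc(OCc9ccccc9)c(OCc9ccccc9)c(OCc9ccccc9)c1)C(=O)[C@@H]2OC | intermediate
31 | (2R,3R,4R)-7-(benzyloxy)-4-methoxy-2-[3,4,5-tris(benzyloxy)phenyl]chroman-3-ol (2,3-cis) | c9ccccc9COc1ccc2c(c1)O[C@H](c1cc(OCc9ccccc9)c(OCc9ccccc9)c(OCc9ccccc9)c1)[C@H](O)[C@@H]2OC | intermediate
32 | (2R,3R,4R)-7-(benzyloxy)-6-bromo-4-methoxy-2-[3,4,5-tris(benzyloxy)phenyl]chroman-3-ol | c9ccccc9COc1c(Br)cc2c(c1)O[C@H](c1cc(OCc9ccccc9)c(OCc9ccccc9)c(OCc9ccccc9)c1)[C@H](O)[C@@H]2OC | intermediate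
33 | protected trimer: 25 bearing at C8 the (2R,3R,4R)-7-(benzyloxy)-6-bromo-3-hydroxy-2-[3,4,5-tris(benzyloxy)phenyl]chroman-4-yl group (3,4-trans) | c9ccccc9COc1c(Br)cc2c(c1)O[C@H](c1cc(OCc9ccccc9)c(OCc9ccccc9)c(OCc9ccccc9)c1)[C@H](O)[C@H]2c1c(O)c(Br)cc2c1O[C@H](c1cc(OCc9ccccc9)c(OCc9ccccc9)c(OCc9ccccc9)c1)[C@H](OCc9ccccc9)[C@@H]2c1c(OCc9ccccc9)c(Br)c(OCc9ccccc9)c2c1O[C@H](c1ccc(OCc9ccccc9)c(OCc9ccccc9)c1)[C@H](OCc9ccccc9)C2 | intermediate
34 | target trimer, epirobinetinidol-(4β→8)-epirobinetinidol-(4α→8)-epicatechin: top (2R,3R,4R), middle (2R,3R,4S), bottom (2R,3R) | Oc1ccc2c(c1)O[C@H](c1cc(O)c(O)c(O)c1)[C@H](O)[C@H]2c1c(O)ccc2c1O[C@H](c1cc(O)c(O)c(O)c1)[C@H](O)[C@@H]2c1c(O)cc(O)c2c1O[C@H](c1ccc(O)c(O)c1)[C@H](O)C2 | target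

## Step count and least certain steps

Total: 24 steps. Longest linear sequence: 17 steps (steps 1–6, 8–13, 15–17, 23, 24).

Step 8 (key step). Most likely to go wrong: the conjugate addition may be slow or fail because the β-aryl group of the iminium ion is electron-rich and doubly ortho-substituted and the brominated phenol is only moderately nucleophilic. In the second stage the peroxide may oxidise the amine faster than the lactol reopens to the aldehyde, and control by the amine may be eroded by the bulky neighbouring C4 centre, giving the 3,4-trans isomer. Fallback with known chemistry, setting out from 9 and 11 and returning at 19: the two-component reaction is run without 12 and stopped at lactol 13, which is oxidised (TEMPO, PhI(OAc)2) to the dihydrocoumarin F1. Its enolate (KN(SiMe3)2, THF, −78 °C) is hydroxylated with 2-(phenylsulfonyl)-3-phenyloxaziridine on the face away from the C4 aryl group to the trans hydroxy lactone F2. Benzylation with benzyl 2,2,2-trichloroacetimidate and catalytic TfOH gives the trans benzyl ether F3. Deprotonation (LiN(SiMe3)2, −78 °C) and kinetic protonation of the enolate by a hindered phenol, again anti to the C4 aryl group, places the benzyloxy group cis and gives 19.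

Step 23. Most likely to go wrong: attack at a carbon lying between two oxygens and meta to bromine is slow, so self-alkylation of the electrophile at its own C8, O-alkylation, or proton loss from the cation may take over. Fallback from 32, returning at 33: the methoxy group is exchanged for a benzylsulfanyl group (BnSH, BF3·OEt2, −40 °C; the thiol outcompetes every ring carbon) to give the thioether F4, and F4 is coupled with 25 under neutral thiophilic activation (AgBF4, THF, 0 °C), which forms the cation irreversibly without a protic or oxophilic acid.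

Step 16. Most likely to go wrong: proton loss from the 2-aryl oxocarbenium ion to the flav-2-ene, which erases C3, or incomplete facial selectivity of hydride delivery. Fallback from 23, returning at 24: the open hydroxy ketone form of 23 is reduced under chelation control through the C3 benzyloxy group (Zn(BH4)2, Et2O, −20 °C) to the anti carbinol F5, and the phenol closes ring C by Mitsunobu reaction (PPh3, DIAD, THF) with inversion at C2.

Step 15. Most likely to go wrong: a second addition to the ring-opened ketone, enolisation of the lactone at C3, or bromine–lithium exchange with the aryl bromides of 19. Fallback from 19, returning at 23: the lactone is opened with MeNHOMe·HCl and i-PrMgCl (THF, −20 °C) to the Weinreb amide F6, which takes up 22 (two equivalents, the first consumed by the phenol) only once; the ketone closes to 23 on work-up.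

Step 22. Most likely to go wrong: competing bromination of the pyrogallol ring B, because its free positions are also activated by two ether oxygens. Fallback from 31, returning at 34: bromination is driven with NBS (2.2 equiv) to the defined 6,2'-dibromide F7, which is coupled with 25 as in step 23 to the trimer F8; the extra bromine leaves in the final hydrogenolysis, which gives 34.

## Further compounds

F1 | step 8 | (4S)-7-(allyloxy)-6-bromo-4-Ep-chroman-2-one | c1c(OCC=C)c(Br)cc2c1OC(=O)C[C@@H]2c1c(OCc9ccccc9)c(Br)c(OCc9ccccc9)c2c1O[C@H](c1ccc(OCc9ccccc9)c(OCc9ccccc9)c1)[C@H](OCc9ccccc9)C2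
F2 | step 8 | (3S,4S)-7-(allyloxy)-6-bromo-3-hydroxy-4-Ep-chroman-2-one (3,4-trans) | c1c(OCC=C)c(Br)cc2c1OC(=O)[C@@H](O)[C@@H]2c1c(OCc9ccccc9)c(Br)c(OCc9ccccc9)c2c1O[C@H](c1ccc(OCc9ccccc9)c(OCc9ccccc9)c1)[C@H](OCc9ccccc9)C2
F3 | step 8 | (3S,4S)-7-(allyloxy)-3-(benzyloxy)-6-bromo-4-Ep-chroman-2-one (3,4-trans) | c1c(OCC=C)c(Br)cc2c1OC(=O)[C@@H](OCc9ccccc9)[C@@H]2c1c(OCc9ccccc9)c(Br)c(OCc9ccccc9)c2c1O[C@H](c1ccc(OCc9ccccc9)c(OCc9ccccc9)c1)[C@H](OCc9ccccc9)C2
F4 | step 23 | 4-(benzylsulfanyl) analogue of 32, sulfur trans to the C3 hydroxyl | c9ccccc9COc1c(Br)cc2c(c1)O[C@H](c1cc(OCc9ccccc9)c(OCc9ccccc9)c(OCc9ccccc9)c1)[C@H](O)[C@H]2SCc9ccccc9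
F5 | step 16 | ring-opened diol of 23: free phenol at O1, C2 carbinol anti to the C3 benzyloxy group | Oc1cc(OCC=C)c(Br)cc1[C@H]([C@@H](OCc9ccccc9)[C@@H](O)c1cc(OCc9ccccc9)c(OCc9ccccc9)c(OCc9ccccc9)c1)c1c(OCc9ccccc9)c(Br)c(OCc9ccccc9)c2c1O[C@H](c1ccc(OCc9ccccc9)c(OCc9ccccc9)c1)[C@H](OCc9ccccc9)C2
F6 | step 15 | (2R,3S)-3-[4-(allyloxy)-5-bromo-2-hydroxyphenyl]-2-(benzyloxy)-N-methoxy-N-methyl-3-Ep-propanamide | Oc1cc(OCC=C)c(Br)cc1[C@H]([C@@H](OCc9ccccc9)C(=O)N(C)OC)c1c(OCc9ccccc9)c(Br)c(OCc9ccccc9)c2c1O[C@H](c1ccc(OCc9ccccc9)c(OCc9ccccc9)c1)[C@H](OCc9ccccc9)C2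
F7 | step 22 | 6,2'-dibromide: 7-(benzyloxy)-6-bromo-2-[2-bromo-3,4,5-tris(benzyloxy)phenyl]-4-methoxychroman-3-ol, configuration as in 32 | c9ccccc9COc1c(Br)cc2c(c1)O[C@H](c1c(Br)c(OCc9ccccc9)c(OCc9ccccc9)c(OCc9ccccc9)c1)[C@H](O)[C@@H]2OC
F8 | step 22 | protected trimer as 33 with an additional bromine at C2' of the top ring B | c9ccccc9COc1c(Br)cc2c(c1)O[C@H](c1c(Br)c(OCc9ccccc9)c(OCc9ccccc9)c(OCc9ccccc9)c1)[C@H](O)[C@H]2c1c(O)c(Br)cc2c1O[C@H](c1cc(OCc9ccccc9)c(OCc9ccccc9)c(OCc9ccccc9)c1)[C@H](OCc9ccccc9)[C@@H]2c1c(OCc9ccccc9)c(Br)c(OCc9ccccc9)c2c1O[C@H](c1ccc(OCc9ccccc9)c(OCc9ccccc9)c1)[C@H](OCc9ccccc9)C2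
A1 | alternative 1 | benzylated top flavan bonded through C4 to the new middle ring A (free C8a hydroxyl, C7 triisopropylsilyl ether, dimethyl acetal on C4a) | c9ccccc9COc1ccc2c(c1)O[C@H](c1cc(OCc9ccccc9)c(OCc9ccccc9)c(OCc9ccccc9)c1)[C@H](OCc9ccccc9)[C@H]2c1c(O)c(C(OC)OC)ccc1O[Si](C(C)C)(C(C)C)C(C)C
A2 | alternative 1 | benzylated top flavan carrying a (triisopropylsilyloxy)ethynyl group at C4 (trans to O3) | c9ccccc9COc1ccc2c(c1)O[C@H](c1cc(OCc9ccccc9)c(OCc9ccccc9)c(OCc9ccccc9)c1)[C@H](OCc9ccccc9)[C@H]2C#CO[Si](C(C)C)(C(C)C)C(C)C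
A3 | alternative 1 | (E)-1-diazo-5,5-dimethoxypent-3-en-2-one | [N-]=[N+]=CC(=O)/C=C/C(OC)OC
A4 | alternative 2 | benzylated all-cis middle–bottom dimer with free C3 hydroxyl | c1c(OCc9ccccc9)ccc2c1O[C@H](c1cc(OCc9ccccc9)c(OCc9ccccc9)c(OCc9ccccc9)c1)[C@H](O)[C@@H]2c1c(OCc9ccccc9)cc(OCc9ccccc9)c2c1O[C@H](c1ccc(OCc9ccccc9)c(OCc9ccccc9)c1)[C@H](OCc9ccccc9)C2
A5 | alternative 2 | (Z)-1,3-diarylpropene: 5-(benzyloxy)-2-[1-(penta-O-benzylepicatechin-8-yl)-3-(3,4,5-tris(benzyloxy)phenyl)prop-2-enyl]phenol | Oc1cc(OCc9ccccc9)ccc1[C@H](/C=C\c1cc(OCc9ccccc9)c(OCc9ccccc9)c(OCc9ccccc9)c1)c1c(OCc9ccccc9)cc(OCc9ccccc9)c2c1O[C@H](c1ccc(OCc9ccccc9)c(OCc9ccccc9)c1)[C@H](OCc9ccccc9)C2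
A6 | alternative 3 | benzylated top flavan carrying at C4 the 2-(allyloxy)-6-(benzyloxy)-3-bromophenyl group (future middle ring A) | c9ccccc9COc1ccc2c(c1)O[C@H](c1cc(OCc9ccccc9)c(OCc9ccccc9)c(OCc9ccccc9)c1)[C@H](OCc9ccccc9)[C@H]2c1c(OCC=C)c(Br)ccc1OCc9ccccc9
A7 | alternative 3 | acyclic carbinol: 3-(benzyloxy)phenyl ether of the C2 alcohol, C3 benzyl ether, C4 carbinol bearing the 2-(allyloxy)-6-(benzyloxy)-3-bromophenyl group | c9ccccc9COc1cccc(c1)O[C@H](c1cc(OCc9ccccc9)c(OCc9ccccc9)c(OCc9ccccc9)c1)[C@H](OCc9ccccc9)C(O)c1c(OCC=C)c(Br)ccc1OCc9ccccc9
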